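**Plan**

- Cuts: the aryl ether bond O1–C8a is cut first, at the quinone monoketal oxidation level, giving a C8a‑methoxy C6‑phenol whose C2 carries a free tertiary hydroxyl. The C3=C4 alkene is then traced back to an alkyne, and the C4–C4a bond is cut into an aryl iodide and a C20 alkynol derived from phytol.
- Enabling feature: O1 links the tertiary allylic carbon C2 to arene carbon C8a, and C8a lies para to the C6 hydroxyl of ring A. Two‑electron oxidation of that phenol therefore makes C8a electrophilic while the Z C3=C4 alkene holds the C2 hydroxyl beside it, so ring B (the pyran) can close without breaking the C2–O bond.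
- Forward order: phytol to the (S)‑alkynol (steps 1–3); 2,5‑dimethylanisole to the iodoaryl acetate (steps 4–6); chain joined to ring A by Sonogashira coupling (step 7); Z alkene and free phenol (steps 8, 9); ring B closed oxidatively (step 10); ring A restored by reduction (step 11).
- Stereochemistry: C4' and C8' come unchanged from natural phytol (its C7 and C11). C2 is set by the Katsuki–Sharpless epoxidation of phytol with L‑(+)‑diethyl tartrate and is not disturbed afterwards. The ketal carbon C8a is stereogenic only in the product of step 10 and vanishes in step 11.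

Key step: step 10

Remark: chromene numbering (O1, C2, C3, C4, C4a, C5–C8, C8a; side chain C1' onward) is used for the target and, by correspondence, for its precursors; commercial natural phytol is taken to be the pure (2E,7R,11R) isomer.

**Step 1**
Reactants: 1 (2E,7R,11R)‑phytol
Product: 2 [(2S,3S)‑3‑methyl‑3‑[(4R,8R)‑4,8,12‑trimethyltridecyl]oxiran‑2‑yl]methanol ((2S,3S)‑2,3‑epoxyphytol)
Conditions: Ti(OiPr)4 (10 mol%), L‑(+)‑diethyl tartrate (12 mol%), t‑BuOOH (2 equiv, in isooctane), 4 Å molecular sieves, CH2Cl2, −20 °C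
Reagents that add atoms: tert‑butyl hydroperoxide, CC(C)(C)OO
Why: Katsuki–Sharpless asymmetric epoxidation, in which the allylic hydroxyl binds the catalyst formed from Ti(OiPr)4 and the tartrate, and L‑(+)‑diethyl tartrate directs the peroxide oxygen to the alkene face that gives the (2S,3S)‑epoxide (the sense established for geraniol, the lower homologue of this (E)‑3‑methylalk‑2‑en‑1‑ol), so the future C2 configuration is set here while C7 and C11 are remote spectators.

**Step 2**
Reactants: 2 (2S,3S)‑2,3‑epoxyphytol
Product: 3 (2S,3R)‑3‑(chloromethyl)‑2‑methyl‑2‑[(4R,8R)‑4,8,12‑trimethyltridecyl]oxirane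
Conditions: PPh3 (1.3 equiv), CCl4, NaHCO3 (0.1 equiv), reflux
Reagents that add atoms: carbon tetrachloride, ClC(Cl)(Cl)Cl
Why: Appel chlorination, in which chloride displaces the alkoxyphosphonium group at the primary carbon under near‑neutral conditions that leave the trisubstituted epoxide and all stereocentres untouched (the epoxide CH changes its descriptor from S to R only because CH2Cl now outranks the ring carbon).

**Step 3**
Reactants: 3 (2S,3R)‑3‑(chloromethyl)‑2‑methyl‑2‑[(4R,8R)‑4,8,12‑trimethyltridecyl]oxirane
Product: 5 (3S,7R,11R)‑3,7,11,15‑tetramethylhexadec‑1‑yn‑3‑ol, via lithium 1‑chloroalk‑1‑en‑3‑olate 4 (not isolated)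
Conditions: n‑BuLi (3.3 equiv), THF, −40 °C to 0 °C; then H2O
Reagents that add atoms: none
Why: base‑induced fragmentation of a 2,3‑epoxy chloride to a propargylic alcohol, in which lithiation alpha to chlorine opens the epoxide by beta‑elimination to alkoxide 4, a second equivalent of base eliminates HCl to the alkyne and a third deprotonates it, so the C3–O bond is never broken and the tertiary carbinol keeps the S configuration.

**Step 4**
Reactants: 6 2,5‑dimethylanisole
Product: 7 1‑(4‑methoxy‑2,5‑dimethylphenyl)ethan‑1‑one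
Conditions: AcCl (1.1 equiv), AlCl3 (1.2 equiv), CH2Cl2, 0 °C; then ice/aq. HCl
Reagents that add atoms: acetyl chloride, CC(=O)Cl
Why: Friedel–Crafts acylation, which should go to the position para to the methoxy group (also ortho to a methyl group), the most activated and least hindered site of the ring.

**Step 5**
Reactants: 7 1‑(4‑methoxy‑2,5‑dimethylphenyl)ethan‑1‑one
Product: 8 4‑methoxy‑2,5‑dimethylphenyl acetate
Conditions: mCPBA (1.5 equiv), CH2Cl2, rt to 40 °C
Reagents that add atoms: mCPBA (3‑chloroperoxybenzoic acid), OOC(=O)c1cccc(Cl)c1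
Why: Baeyer–Villiger oxidation, in which the electron‑rich aryl group migrates in preference to methyl, so the ketone becomes the aryl acetate that carries the future C6 oxygen already protected.

**Step 6**
Reactants: 8 4‑methoxy‑2,5‑dimethylphenyl acetate
Product: 9 3‑iodo‑4‑methoxy‑2,5‑dimethylphenyl acetate
Conditions: NIS (1.1 equiv), CF3CO2H (0.3 equiv), MeCN, rt, dark
Reagents that add atoms: N‑iodosuccinimide, O=C1CCC(=O)N1I
Why: electrophilic aromatic iodination, directed by the methoxy group to its only free ortho position (C3 of 8, the future C4a), since the acetoxy group activates its own ortho position far less.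

**Step 7**
Reactants: 9 3‑iodo‑4‑methoxy‑2,5‑dimethylphenyl acetate; 5 (3S,7R,11R)‑3,7,11,15‑tetramethylhexadec‑1‑yn‑3‑ol (1.1 equiv)
Product: 10 3‑[(3S,7R,11R)‑3‑hydroxy‑3,7,11,15‑tetramethylhexadec‑1‑yn‑1‑yl]‑4‑methoxy‑2,5‑dimethylphenyl acetate
Conditions: Pd(PPh3)2Cl2 (3 mol%), CuI (5 mol%), Et3N/THF 1:1 (degassed), 60 °C
Reagents that add atoms: none
Why: Sonogashira coupling (oxidative addition of the aryl iodide to zerovalent palladium, transfer of the alkynyl group by way of CuI and Et3N, reductive elimination), which forms the future C4–C4a bond, tolerates the free tertiary hydroxyl and the aryl acetate, and does not touch the stereocentres.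

**Step 8**
Reactants: 10 3‑[(3S,7R,11R)‑3‑hydroxy‑3,7,11,15‑tetramethylhexadec‑1‑yn‑1‑yl]‑4‑methoxy‑2,5‑dimethylphenyl acetate
Product: 11 3‑[(1Z,3S,7R,11R)‑3‑hydroxy‑3,7,11,15‑tetramethylhexadec‑1‑en‑1‑yl]‑4‑methoxy‑2,5‑dimethylphenyl acetate
Conditions: H2 (1 atm), Pd/CaCO3–Pb(OAc)2 (Lindlar catalyst), quinoline, EtOAc, rt; stopped after 1 equiv H2
Reagents that add atoms: none
Why: Lindlar semihydrogenation, in which both hydrogens are delivered to the same face of the alkyne on the lead‑poisoned palladium surface and quinoline suppresses further reduction, so the Z alkene needed to place the C2 hydroxyl next to C8a should result.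

**Step 9**
Reactants: 11 3‑[(1Z,3S,7R,11R)‑3‑hydroxy‑3,7,11,15‑tetramethylhexadec‑1‑en‑1‑yl]‑4‑methoxy‑2,5‑dimethylphenyl acetate
Product: 12 3‑[(1Z,3S,7R,11R)‑3‑hydroxy‑3,7,11,15‑tetramethylhexadec‑1‑en‑1‑yl]‑4‑methoxy‑2,5‑dimethylphenol
Conditions: K2CO3 (0.2 equiv), MeOH/THF 2:1, 0 °C to rt, argon
Reagents that add atoms: none
Why: base‑catalysed transesterification (methanolysis) of the aryl acetate, mild enough to leave the Z alkene and the tertiary allylic alcohol unchanged.

**Step 10**
Reactants: 12 3‑[(1Z,3S,7R,11R)‑3‑hydroxy‑3,7,11,15‑tetramethylhexadec‑1‑en‑1‑yl]‑4‑methoxy‑2,5‑dimethylphenol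
Product: 13 (2S)‑8a‑methoxy‑2,5,8‑trimethyl‑2‑[(4R,8R)‑4,8,12‑trimethyltridecyl]‑2H‑chromen‑6(8aH)‑one (both C8a epimers)
Conditions: PhI(OAc)2 (1.1 equiv), CH2Cl2 (0.01 M), 0 °C; aq. NaHCO3 work‑up
Reagents that add atoms: none
Why: Ligand exchange of the C6 phenol at trivalent iodine, followed by loss of iodobenzene and acetate, removes two electrons and leaves a para‑quinoid oxocarbenium ion whose positive charge rests on C8a, stabilised by the methoxy group; the tertiary hydroxyl, held beside C8a by the Z C3=C4 alkene, adds there and forms the O1–C8a bond. The closest known reaction type is the oxidation of para‑alkoxyphenols with PhI(OAc)2 (or at an anode) to quinone monoketals with capture by an alcohol, tethered alcohols included, and the 8a‑alkoxy ketals formed when tocopherols are oxidised in alcohols are close relatives of 13. Ring B closes in a 6‑exo‑trig mode, the attacked C8a=O+Me bond lying outside the new ring. C8a becomes a stereocentre under no control, which is harmless because step 11 returns it to sp2, and C2 keeps its S configuration because the C2–O bond is not broken, something an ionising etherification of this tertiary allylic alcohol could not guarantee. The step needs chemoselectivity (attack at C8a by the internal hydroxyl, not by acetate or water and not at C7), and this is secured by the methoxy group localising the charge at C8a, by the six‑membered transition state that the Z alkene enforces, and by a dilute non‑nucleophilic solvent.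

**Step 11**
Reactants: 13 (2S)‑8a‑methoxy‑2,5,8‑trimethyl‑2‑[(4R,8R)‑4,8,12‑trimethyltridecyl]‑2H‑chromen‑6(8aH)‑one
Product: 14 (2S)‑2,5,8‑trimethyl‑2‑[(4R,8R)‑4,8,12‑trimethyltridecyl]‑2H‑chromen‑6‑ol
Conditions: Zn dust (10 equiv), AcOH/THF 1:5, 0 °C to rt, argon
Reagents that add atoms: none
Why: reductive rearomatisation of a quinone monoketal by zinc in acetic acid, in which two electrons and two protons are delivered to the dienone, the exocyclic methoxy group is lost in preference to the ring oxygen (its loss keeps ring B and passes through the more substituted cyclic oxocarbenium ion, the course known for the reduction of 8a‑alkoxy ketals of tocopherols), ring A is restored, C8a returns to sp2 and C2 is untouched.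

**Compound list**

1 | (2E,7R,11R)‑3,7,11,15‑tetramethylhexadec‑2‑en‑1‑ol (natural phytol) | OC/C=C(\C)CCC[C@H](C)CCC[C@H](C)CCCC(C)C | starting material
2 | [(2S,3S)‑3‑methyl‑3‑[(4R,8R)‑4,8,12‑trimethyltridecyl]oxiran‑2‑yl]methanol | OC[C@@H]1O[C@@]1(C)CCC[C@H](C)CCC[C@H](C)CCCC(C)C | intermediate
3 | (2S,3R)‑3‑(chloromethyl)‑2‑methyl‑2‑[(4R,8R)‑4,8,12‑trimethyltridecyl]oxirane | ClC[C@@H]1O[C@@]1(C)CCC[C@H](C)CCC[C@H](C)CCCC(C)C | intermediate
4 | lithium (3S,7R,11R)‑1‑chloro‑3,7,11,15‑tetramethylhexadec‑1‑en‑3‑olate (alkene geometry not defined; not isolated) | ClC=C[C@@](C)([O-])CCC[C@H](C)CCC[C@H](C)CCCC(C)C.[Li+] | intermediate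
5 | (3S,7R,11R)‑3,7,11,15‑tetramethylhexadec‑1‑yn‑3‑ol | C#C[C@@](C)(O)CCC[C@H](C)CCC[C@H](C)CCCC(C)C | intermediate
6 | 2,5‑dimethylanisole (2‑methoxy‑1,4‑dimethylbenzene) | COc1cc(C)ccc1C | starting material
7 | 1‑(4‑methoxy‑2,5‑dimethylphenyl)ethan‑1‑one | CC(=O)c1cc(C)c(OC)cc1C | intermediate
8 | 4‑methoxy‑2,5‑dimethylphenyl acetate | CC(=O)Oc1cc(C)c(OC)cc1C | intermediate
9 | 3‑iodo‑4‑methoxy‑2,5‑dimethylphenyl acetate | CC(=O)Oc1cc(C)c(OC)c(I)c1C | intermediate
10 | 3‑[(3S,7R,11R)‑3‑hydroxy‑3,7,11,15‑tetramethylhexadec‑1‑yn‑1‑yl]‑4‑methoxy‑2,5‑dimethylphenyl acetate | CC(=O)Oc1cc(C)c(OC)c(C#C[C@@](C)(O)CCC[C@H](C)CCC[C@H](C)CCCC(C)C)c1C | intermediate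
11 | 3‑[(1Z,3S,7R,11R)‑3‑hydroxy‑3,7,11,15‑tetramethylhexadec‑1‑en‑1‑yl]‑4‑methoxy‑2,5‑dimethylphenyl acetate | CC(=O)Oc1cc(C)c(OC)c(/C=C\[C@@](C)(O)CCC[C@H](C)CCC[C@H](C)CCCC(C)C)c1C | intermediate
12 | 3‑[(1Z,3S,7R,11R)‑3‑hydroxy‑3,7,11,15‑tetramethylhexadec‑1‑en‑1‑yl]‑4‑methoxy‑2,5‑dimethylphenol | Cc1cc(O)c(C)c(/C=C\[C@@](C)(O)CCC[C@H](C)CCC[C@H](C)CCCC(C)C)c1OC | intermediate
13 | (2S)‑8a‑methoxy‑2,5,8‑trimethyl‑2‑[(4R,8R)‑4,8,12‑trimethyltridecyl]‑2H‑chromen‑6(8aH)‑one (both C8a epimers) | COC12O[C@@](C)(CCC[C@H](C)CCC[C@H](C)CCCC(C)C)C=CC1=C(C)C(=O)C=C2C | intermediate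
14 | (2S)‑2,5,8‑trimethyl‑2‑[(4R,8R)‑4,8,12‑trimethyltridecyl]‑2H‑chromen‑6‑ol | Cc1cc(O)c(C)c2c1O[C@@](C)(CCC[C@H](C)CCC[C@H](C)CCCC(C)C)C=C2 | target

**Step count and risks**

Total step count: 11. Longest linear sequence: 8 steps (steps 1–3 and 7–11 from phytol; steps 4–11 from 2,5‑dimethylanisole).

Steps most likely to fail:

Step 10. The para‑quinoid cation may be intercepted by acetate or adventitious water faster than by the hindered tertiary hydroxyl; such adducts collapse with loss of methanol to a quinone, and the acetic acid released may also ionise the tertiary allylic alcohol. The fallback sets out from 12 and comes back at 13, and it separates oxidation from ring closure. PhI(OAc)2 in MeOH at 0 °C, the usual way to quinone monoketals of para‑methoxyphenols, should let the solvent capture C8a and give 3‑[(1Z,3S,7R,11R)‑3‑hydroxy‑3,7,11,15‑tetramethylhexadec‑1‑en‑1‑yl]‑4,4‑dimethoxy‑2,5‑dimethylcyclohexa‑2,5‑dien‑1‑one F1. PPTS (catalytic) in CH2Cl2 over 5 Å molecular sieves should then exchange one methoxy group for the tethered hydroxyl (acid‑catalysed transketalisation driven by removal of methanol), which forms the same O1–C8a bond and gives 13.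

Step 11. Electron transfer from zinc may expel the ring alkoxide instead of methoxide, which only returns 12, or may reduce the C3=C4–C4a=C5 dienone in a conjugate sense. The fallback sets out from 13 and comes back at 14, and it separates hydride delivery from ionisation. iBu2AlH in toluene at −78 °C should reduce the C6 carbonyl in a 1,2 sense to (2S)‑8a‑methoxy‑2,5,8‑trimethyl‑2‑[(4R,8R)‑4,8,12‑trimethyltridecyl]‑6,8a‑dihydro‑2H‑chromen‑6‑ol F2, as a mixture of epimers at C6 and C8a. PPTS (catalytic) in CH2Cl2 at 0 °C should then ionise the ketal by exocyclic loss of methanol, as in the acid cleavage of a pyranoside, and loss of the C6 proton from the cation stabilised by the ring oxygen should aromatise ring A to 14.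

Step 8. Hydrogen uptake may stall at the hindered alkyne, which is flanked by the di‑ortho‑substituted arene and the tertiary carbinol, or may run on to the saturated chain; either course removes the Z alkene on which step 10 depends. The fallback sets out from 10 and comes back at 11, and it replaces catalytic hydrogenation by a stoichiometric metal reduction. Zinc dust activated with Cu(OAc)2 and AgNO3 in MeOH/H2O/THF at 40 °C should reduce the aryl‑ and hydroxyl‑activated triple bond to the cis alkene by electron transfer and protonation at the metal surface, without reducing the alkene further; no new compound is made (F0).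

**Further compounds**

F1 | step 10 | 3‑[(1Z,3S,7R,11R)‑3‑hydroxy‑3,7,11,15‑tetramethylhexadec‑1‑en‑1‑yl]‑4,4‑dimethoxy‑2,5‑dimethylcyclohexa‑2,5‑dien‑1‑one | COC1(OC)C(C)=CC(=O)C(C)=C1/C=C\[C@@](C)(O)CCC[C@H](C)CCC[C@H](C)CCCC(C)C
F2 | step 11 | (2S)‑8a‑methoxy‑2,5,8‑trimethyl‑2‑[(4R,8R)‑4,8,12‑trimethyltridecyl]‑6,8a‑dihydro‑2H‑chromen‑6‑ol | COC12O[C@@](C)(CCC[C@H](C)CCC[C@H](C)CCCC(C)C)C=CC1=C(C)C(O)C=C2C
F0 | step 8 | none | none
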